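The readings are calculated with constants of no real substance, noise included.

The amounts in hand were two runs at the same equivalents: larch, which is the asked flask followed for an hour, and maple, at a lower charge.

| setting | larch | maple | flask |
|---|---|---|---|
| starting material | 0.059 M | 0.040 M | 0.059 M |
| reagent in the second phase | 1.2 equiv | 1.2 equiv | 1.20 equiv |
| remark | the very flask that is asked about, followed so far | run made earlier |  |
| time |  |  | 8.0 h |
| volume of the second phase over the first |  |  | 2.0 |
larch run (percent of the starting material charged)

| time / min | target / % | starting material / % |
|---|---|---|
| 10.0 | 56 | 39 |
| 20.0 | 52 | 37 |
| 30.0 | 48 | 37 |
| 40.0 | 42 | 38 |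
| 50.0 | 44 | 38 |
| 60.0 | 36 | 36 |

maple run (percent of the starting material charged)

| time / h | target / % | starting material / % |
|---|---|---|
| 0.500 | 45 | 44 |
| 1.00 | 39 | 45 |
| 1.50 | 30 | 44 |
| 2.00 | 26 | 45 |
| 2.50 | 22 | 39 |
| 3.00 | 20 | 41 |

(scatter of a reading: 2 percentage points)
- a species is counted by the starting material in it: one side product counts as two
- in the second phase: reagent in the second phase; everything else is in the first
- charges count per volume of the first phase; a concentration in a rate is the amount of a species over the volume of its own phase; every rate counts per litre of the first phase
- candidate steps: reagent in the reaction phase <-> reagent in the second phase; starting material + reagent in the reaction phase <-> target; 2 reagent in the reaction phase -> self-condensation product; starting material + target -> side product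
- the earlier runs hold the two phases in the same ratio of volumes as the flask asked about
1. target at 8.0 h, in percent of the starting material charged
2. the change that raises the amount of target at 8.0 h, in percent of the starting material charged most ("none" if none brings more than 2 percentage points) (green / teal / none)
3. amount of target at 8.0 h, in percent of the starting material charged, after teal

In larch starting material stayed near 36% while target sank, so I followed x = c(starting material)/c(target). If the addition is a fast pre-equilibrium, x varies inversely with c(reagent in the reaction phase). If that reagent is lost by second-order self-condensation, x then climbs linearly at a slope independent of the charge. I called this slope the climb, the growth of x per hour: 0.364 h⁻¹ in larch, and 0.429 h⁻¹ in maple.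

The larch line starts at 0.636 and reaches 3.55 at 8.0 h.

How much starting material and target together survive? Each side product consumes one of each, so the inverse of this pool rises with ln(1+x)+1/(1+x). Scaled on the larch readings, that left 26.2%, and target is the pool over 1+x: 5.76%.

Would more reagent help? On this picture green lowers the start of the line but not the climb. Even wiping out the start, with the pool held, gains 0.94 percentage points, less than the margin. Target stood at 56% by 10.0 min, far earlier than the asked time, so I expected nothing from teal. My choice was none.

The forecast gave 7%, green and 7%, holding that “second-order loss forgets the initial amount”. It parted from me on the choice.

The flask gave 6.10%; best was none, with green at 0.51 points and teal at −0.014 points, and 6.09% after teal.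

    reagent in the reaction phase ⇌ reagent in the second phase, rate k1*([reagent in the reaction phase] - [reagent in the second phase]/K1) per volume of the first phase (partition coefficient = 0.500, kL = 0.0104 s⁻¹)
    starting material + reagent in the reaction phase ⇌ target (K = 91.0 L mol⁻¹, k = 2.28 L mol⁻¹ s⁻¹)
    2 reagent in the reaction phase → self-condensation product (k = 0.0133 L mol⁻¹ s⁻¹)
    starting material + target → side product (k = 0.00316 L mol⁻¹ s⁻¹)

At 8.00 h the addition by itself had a relaxation half-life of 0.181 min, far shorter than the run, while half of the self-condensation turnover up to that time was done by 1.21 h. Side product kept growing, to 69.7% at 8.00 h. At 8.00 h x in the flask stood at 3.97, against the 3.55 of my larch line.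

For the neighbour, the same flask read at 2.0 h, the larch line with its climb gives x = 1.36. That flask stood at 1.33, with target at 25.9%.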